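**Retrosynthetic overview**

1. C6–C7 is formed last by a Nozaki–Hiyama–Kishi closure of the ten-membered carbocycle (C7 alkenyl iodide, C6 aldehyde). Before that, C8–C9 comes from C-propargylation of a C9 lactol, whose formation closes the tetrahydrofuran ring, and C4–C5 from a chelate-controlled allylation.
2. The oxepane (O-b, C3, C2, C1, C14, C15, C16) is made by one-carbon ring expansion of a six-membered lactol silyl acetal (O-b–C2 bond). The rhodium carbenoid of methyl 2-diazopropanoate becomes C3 (oxonium ylide, Stevens 1,2-shift of C2), which forms C2–C3, O-b–C3 and the quaternary centre in one step.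
3. Enabling feature: C3 is a fully substituted ether carbon that carries the acyl-level carbon C4 and sits between the ring oxygen O-b and C2, and C2 itself bears a second oxygen (O-a of the tetrahydrofuran). C3 therefore maps onto an ester carbenoid, and O-b–C2 onto an acetal bond whose carbon migrates readily.
4. Ring A and the six-membered acetal ring come from a Diels–Alder reaction of an enantioenriched Achmatowicz pyranone ester with a (Z)-2-silyloxydiene. C14 is then set by epimerisation, C15 by methylenation and hydrogenation, C11 by methylation and hydration.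
5. Order of ring formation: pyranone (from furan) → ring A → oxepane (by expansion) → tetrahydrofuran → ten-membered ring.

Key step: step 13

Remark on position labels: positions are numbered as in the target. C1 and C10 are the ring-fusion carbons of cyclohexane ring A, C2 and C9 the carbons joined by the tetrahydrofuran oxygen O-a, C3 the quaternary ether carbon, C4 the ester carbinol, C6 the allylic carbinol, C7 the methylene-bearing carbon, C11 the tertiary carbinol, C15 the methyl-bearing carbon and C16 the OCH2 carbon of the oxepane, whose oxygen is O-b.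

Assumption (step 5): (S)-benzotetramisole is taken to be the catalyst antipode that gives the (S)-ester 7. If the sense of induction is the opposite, the (R)-catalyst is used and nothing else changes.

**Route**

Step 1
Reactants: 1 3-[(tert-butyldimethylsilyl)oxy]propanal
Product: 2 5-[(tert-butyldimethylsilyl)oxy]pent-1-en-3-ol (racemic)
Conditions: CH2=CHMgBr, THF, −78 °C; aq. NH4Cl
Reagents that add atoms: vinylmagnesium bromide, C=C[Mg]Br
Why: Grignard 1,2-addition to the aldehyde gives the allylic alcohol, whose racemic carbinol centre disappears in step 2.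

Step 2
Reactants: 2 5-[(tert-butyldimethylsilyl)oxy]pent-1-en-3-ol
Product: 3 5-[(tert-butyldimethylsilyl)oxy]pent-1-en-3-one
Conditions: 1,1,1-triacetoxy-1,1-dihydro-1,2-benziodoxol-3(1H)-one, NaHCO3, CH2Cl2, 0 °C
Reagents that add atoms: none
Why: Dess–Martin oxidation converts the secondary allylic alcohol into the vinyl ketone under buffered, non-basic conditions, so the β-silyloxy group is not eliminated.

Step 3
Reactants: 3 5-[(tert-butyldimethylsilyl)oxy]pent-1-en-3-one
Product: 4 (Z)-3,5-bis[(tert-butyldimethylsilyl)oxy]penta-1,3-diene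
Conditions: tBuMe2SiOTf, Et3N, CH2Cl2, −78 to 0 °C
Reagents that add atoms: tert-butyldimethylsilyl trifluoromethanesulfonate, CC(C)(C)[Si](C)(C)OS(=O)(=O)C(F)(F)F
Why: Soft enolisation (silyl triflate and amine) at the only enolisable α-carbon gives the 2-silyloxydiene as the Z enol ether, the usual outcome of this silylation and the isomer in which the CH2OTBS group points outward in the s-cis diene.

Step 4
Reactants: 5 furfuryl alcohol
Product: 6 6-hydroxy-2H-pyran-3(6H)-one (racemic lactol)
Conditions: N-bromosuccinimide, NaHCO3, NaOAc, THF/H2O, 0 °C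
Reagents that add atoms: water, O
Why: Achmatowicz rearrangement (oxidative ring expansion of the furfuryl alcohol through the dihydroxydihydrofuran and the ene-dione) gives the pyranone lactol, which is racemic and configurationally labile at the acetal carbon.

Step 5
Reactants: 6 6-hydroxy-2H-pyran-3(6H)-one
Product: 7 (S)-5-oxo-5,6-dihydro-2H-pyran-2-yl 2-methylpropanoate
Conditions: (iPrCO)2O, (S)-benzotetramisole (5 mol %), iPr2NEt, CHCl3, 0 °C
Reagents that add atoms: 2-methylpropanoic anhydride, CC(C)C(=O)OC(=O)C(C)C
Why: Dynamic kinetic resolution by enantioselective acyl transfer from the acylated isothiourea: the lactol racemises by ring opening while one enantiomer is esterified, which sets the acetal centre (the later C2) as S.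

Step 6
Reactants: 7 (S)-5-oxo-5,6-dihydro-2H-pyran-2-yl 2-methylpropanoate; 4 (Z)-3,5-bis[(tert-butyldimethylsilyl)oxy]penta-1,3-diene
Product: 8 cis-fused Diels–Alder adduct (C2 isobutyrate, C15 ketone, C11 silyl enol ether, C10 CH2OTBS)
Conditions: toluene, 85 °C, BHT (trace), sealed tube
Reagents that add atoms: none
Why: Diels–Alder reaction in which the silyloxy group makes C10 the nucleophilic diene terminus, so C10 bonds to the enone β-carbon C1 (ketone para to silyloxy); addition anti to the C2 acyloxy group and endo to the ketone sets C1 and C10 with C9 cis to C2, while C14 is formed cis and is corrected in step 7.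

Step 7
Reactants: 8 cis-fused Diels–Alder adduct
Product: 9 trans-fused keto lactol (C2 hydroxyl, anomers)
Conditions: K2CO3 (0.2 equiv), MeOH, −10 °C
Reagents that add atoms: none
Why: Methanolysis of the activated anomeric ester frees the lactol, and the same base epimerises C14 (α to the ketone) to the more stable trans ring fusion, as in 1-decalone; C1 and C10 are not α to the ketone and are kept while the lactol stays closed.

Step 8
Reactants: 9 trans-fused keto lactol
Product: 10 C2 triisopropylsilyl acetal of the trans-fused ketone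
Conditions: iPr3SiOTf, 2,6-lutidine, CH2Cl2, −78 °C
Reagents that add atoms: triisopropylsilyl trifluoromethanesulfonate, CC(C)[Si](OS(=O)(=O)C(F)(F)F)(C(C)C)C(C)C
Why: O-silylation of the lactol at −78 °C, where the ketone is not enolised, should put the bulky silyl group on the more accessible equatorial hydroxyl (trans to C10 on C1), which fixes C2.

Step 9
Reactants: 10 C2 triisopropylsilyl acetal of the trans-fused ketone
Product: 11 C15 exocyclic methylene compound
Conditions: Ph3PCH3Br, KOtBu, THF, 0 °C to rt
Reagents that add atoms: methyltriphenylphosphonium bromide (as its ylide), C[P+](c1ccccc1)(c1ccccc1)c1ccccc1.[Br-]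
Why: Wittig methylenation of the ketone by the non-stabilised ylide forms no stereocentre, and C14 already has its thermodynamic configuration.

Step 10
Reactants: 11 C15 exocyclic methylene compound
Product: 12 C15 methyl compound (methyl axial, cis to C13 on C14)
Conditions: H2 (1 atm), RhCl(PPh3)3 (5 mol %), benzene, rt
Reagents that add atoms: none
Why: Homogeneous hydrogenation with the bulky rhodium complex reduces the 1,1-disubstituted alkene and not the trisubstituted silyl enol ether; the catalyst should approach from the equatorial side, as bulky reagents do on the corresponding six-ring ketones, so hydrogen is delivered there and the C15 methyl ends up axial.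

Step 11
Reactants: 12 C15 methyl compound
Product: 14 C11 alkenyl triflate, via lithium enolate 13 (not isolated)
Conditions: MeLi, THF, 0 °C; then N-(5-chloropyridin-2-yl)bis(trifluoromethanesulfonyl)imide, −78 to 0 °C
Reagents that add atoms: N-(5-chloropyridin-2-yl)bis(trifluoromethanesulfonyl)imide, O=S(=O)(N(c1ccc(Cl)cn1)S(=O)(=O)C(F)(F)F)C(F)(F)F
Why: MeLi attacks silicon of the enol silyl ether only and releases the lithium enolate regiospecifically (no equilibration to the C10 enolate), and O-sulfonylation gives the alkenyl triflate, a group inert to carbenoids that holds C11 for later methylation.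

Step 12
Reactants: 15 methyl 2-methyl-3-oxobutanoate
Product: 16 methyl 2-diazopropanoate
Conditions: 4-acetamidobenzenesulfonyl azide, DBU, MeCN, 0 °C to rt
Reagents that add atoms: 4-acetamidobenzenesulfonyl azide, CC(=O)Nc1ccc(cc1)S(=O)(=O)N=[N+]=[N-]
Why: Deacylative diazo transfer (Regitz type): the sulfonyl azide transfers N2 to the α-carbon and the acetyl group leaves on the sulfonamide nitrogen, giving the α-methyl diazo ester.

Step 13
Reactants: 14 C11 alkenyl triflate; 16 methyl 2-diazopropanoate
Product: 18 ring-expanded oxepane methyl ester (C3 quaternary, C2 OTIPS), via oxonium ylide 17 (not isolated)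
Conditions: Rh2(O2CCMe3)4 (1 mol %), 16 (3 equiv, slow addition), CH2Cl2, −78 °C
Reagents that add atoms: none
Why: Proposed new method: the electrophilic rhodium carbenoid from 16 should be captured by the ring oxygen O-b of 14 to give oxonium ylide 17, whose acetal carbon C2 migrates from O-b to the ylide carbon (Stevens 1,2-shift through a tethered radical pair or oxocarbenium–enolate pair), so that C3 is inserted into the O-b–C2 bond. The closest known reaction types are the rhodium- or copper-catalysed ring expansion of cyclic acetals by diazo esters through oxonium ylides and the low-temperature ylide chemistry of α-alkyl-α-diazo esters with bulky rhodium carboxylates; their combination on a lactol silyl acetal is new. The oxepane is closed by C2–C3 bond formation inside the ylide, a one-atom expansion of the six-membered acetal ring to the seven-membered ring. C2 should keep its configuration (retention in the 1,2-shift; the same epimer, silyloxy equatorial and H2 anti to H1, is also favoured if the ion pair recombines), and C3 is set in the ring closure with the flat, smaller ester group pseudoaxial and the methyl pseudoequatorial, which is the required epimer. The step needs ylide formation at O-b and not at the silyl ether oxygens (secured by their silicon substitution and bulk), migration of C2 and not C16 (only C2 bears a second oxygen), and no 1,2-hydride shift of the carbenoid to methyl acrylate (bulky carboxylate ligands, −78 °C, slow addition).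

Step 14
Reactants: 18 ring-expanded oxepane methyl ester
Product: 19 C11-methyl cyclohexene (C11=C12)
Conditions: MeMgBr, Fe(acac)3 (5 mol %), THF/N-methylpyrrolidone, −30 °C
Reagents that add atoms: methylmagnesium bromide, C[Mg]Br
Why: Iron-catalysed cross-coupling of the alkenyl triflate with the methyl Grignard reagent is much faster at −30 °C than addition to the hindered ester and places the C11 methyl on the ring alkene.

Step 15
Reactants: 19 C11-methyl cyclohexene
Product: 21 C11 tertiary alcohol, via tertiary hydroperoxide 20 (not isolated)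
Conditions: Mn(dpm)3 (10 mol %), PhSiH3, O2 (1 atm), iPrOH/CH2Cl2, 0 °C; then P(OEt)3
Reagents that add atoms: dioxygen, O=O
Why: Mukaiyama-type hydration by hydrogen-atom transfer: hydrogen adds to C12, the tertiary C11 radical is trapped by O2 on the axial face opposite the axial CH2OTBS group on C10, and the phosphite reduces the hydroperoxide, which sets C11 with hydroxyl trans to C9.

Step 16
Reactants: 21 C11 tertiary alcohol
Product: 22 C4 aldehyde
Conditions: iBu2AlH (2.5 equiv), CH2Cl2, −78 °C; aq. potassium sodium tartrate
Reagents that add atoms: none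
Why: DIBAL half-reduction of the α-alkoxy ester should stop at the aldehyde because the tetrahedral aluminium alkoxide, chelated by O-b, survives at −78 °C; one equivalent is used up by the tertiary hydroxyl.

Step 17
Reactants: 22 C4 aldehyde
Product: 23 C4 homoallylic alcohol
Conditions: MgBr2·OEt2 (3 equiv), CH2=CHCH2SnBu3, CH2Cl2, −78 to −20 °C
Reagents that add atoms: allyltributylstannane, C=CC[Sn](CCCC)(CCCC)CCCC
Why: Chelation-controlled allylstannane addition: magnesium bridges the aldehyde oxygen and the ring oxygen O-b (the silyl ether oxygen on C2 does not chelate), and the allyl group enters from the side of the C3 methyl, the smaller of the two remaining C3 substituents, which sets C4.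

Step 18
Reactants: 23 C4 homoallylic alcohol
Product: 24 C4 octanoate
Conditions: octanoyl chloride, pyridine, DMAP (cat.), CH2Cl2, 0 °C to rt
Reagents that add atoms: octanoyl chloride, CCCCCCCC(=O)Cl
Why: DMAP-catalysed acylation esterifies the secondary C4 hydroxyl, while the tertiary C11 hydroxyl is too hindered to react under these conditions.

Step 19
Reactants: 24 C4 octanoate
Product: 25 triol (C2, C9 and C11 hydroxyls)
Conditions: aq. HF (48 %), MeCN, rt
Reagents that add atoms: none
Why: Aqueous HF cleaves both silicon–oxygen bonds under acidic conditions in which the octanoate, the alkene and the tertiary alcohol are stable and acyl migration is not base-promoted.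

Step 20
Reactants: 25 triol
Product: 27 C9 lactol with the tetrahydrofuran ring closed (anomers), via hydroxy aldehyde 26 (not isolated)
Conditions: TEMPO (0.2 equiv), PhI(OAc)2 (1.05 equiv), CH2Cl2, 0 °C
Reagents that add atoms: none
Why: Oxoammonium (TEMPO) oxidation is selective for the primary hydroxyl; the C9 aldehyde, cis to C2 on ring A, is trapped at once by the C2 hydroxyl as the five-membered lactol, which closes the tetrahydrofuran ring, and limiting the oxidant to one equivalent keeps the lactol from going on to the lactone.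

Step 21
Reactants: 27 C9 lactol
Product: 28 C9 propargyl compound (terminal alkyne)
Conditions: CH2=C=CHSnBu3, BF3·OEt2, CH2Cl2, −78 °C
Reagents that add atoms: tributyl(propa-1,2-dienyl)stannane, C=C=C[Sn](CCCC)(CCCC)CCCC
Why: BF3 ionises the lactol to the bicyclic oxocarbenium ion, and the allenylstannane attacks C9 (SE2′, giving the propargyl group) from the convex face, anti to ring A on C10, which sets C9 with C8 cis to H10.

Step 22
Reactants: 28 C9 propargyl compound
Product: 30 2-iodoalkene (C7 iodide), via alkenylborane 29 (not isolated)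
Conditions: B-iodo-9-BBN (2.3 equiv), 2,6-di-tert-butylpyridine, CH2Cl2/hexane, −20 to 0 °C; then AcOH; aqueous work-up
Reagents that add atoms: 9-iodo-9-borabicyclo[3.3.1]nonane, IB1C2CCCC1CCC2
Why: cis-Haloboration of the terminal alkyne puts iodine on the internal carbon and acetic acid cleaves the alkenyl carbon–boron bond to the 2-iodoalkene; the alkene does not react, and the tertiary hydroxyl is held as a borinate (the HI set free is taken up by the hindered pyridine) and returns on work-up.

Step 23
Reactants: 30 2-iodoalkene
Product: 32 C6 aldehyde with C7 alkenyl iodide, via vicinal diol 31 (not isolated)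
Conditions: OsO4 (2 mol %), NaIO4, 2,6-lutidine, dioxane/H2O, rt
Reagents that add atoms: sodium periodate (oxygen source by way of OsO4), [Na+].[O-]I(=O)(=O)=O
Why: Lemieux–Johnson oxidation: OsO4 dihydroxylates the monosubstituted alkene much faster than the electron-poor iodoalkene, and periodate cleaves the diol to the aldehyde under buffered conditions that spare the β-acyloxy aldehyde.

Step 24
Reactants: 32 C6 aldehyde with C7 alkenyl iodide
Product: 33 target (CNP0398453.2)
Conditions: CrCl2 (10 equiv), NiCl2 (0.1 equiv), DMSO/THF, rt, 0.003 M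
Reagents that add atoms: none
Why: Nozaki–Hiyama–Kishi reaction: nickel-catalysed formation of the alkenylchromium species and its addition to the aldehyde should close the ten-membered carbocycle at high dilution and give the allylic alcohol beside the exocyclic methylene; C6 is expected to be set by attack on the outer face of the aldehyde in the oxygen-bridged medium ring, the sense known for this type of closure in oxa-bridged nine-membered rings.

**Compound list**

1 | 3-[(tert-butyldimethylsilyl)oxy]propanal | O=CCCO[Si](C)(C)C(C)(C)C | starting material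
2 | 5-[(tert-butyldimethylsilyl)oxy]pent-1-en-3-ol (racemic) | C=CC(O)CCO[Si](C)(C)C(C)(C)C | intermediate
3 | 5-[(tert-butyldimethylsilyl)oxy]pent-1-en-3-one | C=CC(=O)CCO[Si](C)(C)C(C)(C)C | intermediate
4 | (Z)-3,5-bis[(tert-butyldimethylsilyl)oxy]penta-1,3-diene | C=C/C(O[Si](C)(C)C(C)(C)C)=C/CO[Si](C)(C)C(C)(C)C | intermediate
5 | furfuryl alcohol (furan-2-ylmethanol) | OCc1ccco1 | starting material
6 | 6-hydroxy-2H-pyran-3(6H)-one (racemic, labile lactol) | OC1OCC(=O)C=C1 | intermediate
7 | (S)-5-oxo-5,6-dihydro-2H-pyran-2-yl 2-methylpropanoate | CC(C)C(=O)O[C@@H]1OCC(=O)C=C1 | intermediate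
8 | cis-fused Diels–Alder adduct: six-membered O-b ring fused to ring A at C1–C14 (H1, H14 cis); C2 isobutyryloxy trans to C10; C15 ketone; C11 OTBS enol ether (C11=C12); C10 CH2OTBS cis to C2 | CC(C)C(=O)O[C@@H]1OCC(=O)[C@H]2CC=C(O[Si](C)(C)C(C)(C)C)[C@@H](CO[Si](C)(C)C(C)(C)C)[C@@H]12 | intermediate
9 | trans-fused keto lactol (H1, H14 trans; C2 hydroxyl, anomers, equatorial one shown) | O[C@@H]1OCC(=O)[C@@H]2CC=C(O[Si](C)(C)C(C)(C)C)[C@@H](CO[Si](C)(C)C(C)(C)C)[C@@H]12 | intermediate
10 | C2 triisopropylsilyl acetal (equatorial OTIPS) of the trans-fused C15 ketone | CC(C)[Si](O[C@@H]1OCC(=O)[C@@H]2CC=C(O[Si](C)(C)C(C)(C)C)[C@@H](CO[Si](C)(C)C(C)(C)C)[C@@H]12)(C(C)C)C(C)C | intermediate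
11 | C15 exocyclic methylene compound | CC(C)[Si](O[C@@H]1OCC(=C)[C@@H]2CC=C(O[Si](C)(C)C(C)(C)C)[C@@H](CO[Si](C)(C)C(C)(C)C)[C@@H]12)(C(C)C)C(C)C | intermediate
12 | C15 methyl compound (methyl axial, cis to C13) | CC(C)[Si](O[C@@H]1OC[C@H](C)[C@@H]2CC=C(O[Si](C)(C)C(C)(C)C)[C@@H](CO[Si](C)(C)C(C)(C)C)[C@@H]12)(C(C)C)C(C)C | intermediate
13 | lithium C11 enolate (C11=C12), not isolated | CC(C)[Si](O[C@@H]1OC[C@H](C)[C@@H]2CC=C(O[Li])[C@@H](CO[Si](C)(C)C(C)(C)C)[C@@H]12)(C(C)C)C(C)C | intermediate
14 | C11 alkenyl triflate of the bicyclic C2 silyl acetal (key-step substrate) | CC(C)[Si](O[C@@H]1OC[C@H](C)[C@@H]2CC=C(OS(=O)(=O)C(F)(F)F)[C@@H](CO[Si](C)(C)C(C)(C)C)[C@@H]12)(C(C)C)C(C)C | intermediate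
15 | methyl 2-methyl-3-oxobutanoate | CC(=O)C(C)C(=O)OC | starting material
16 | methyl 2-diazopropanoate | COC(=O)C(C)=[N+]=[N-] | intermediate
17 | oxonium ylide at O-b (ylide carbon = future C3), not isolated | CC(C)[Si](O[C@@H]1[O+]([C-](C)C(=O)OC)C[C@H](C)[C@@H]2CC=C(OS(=O)(=O)C(F)(F)F)[C@@H](CO[Si](C)(C)C(C)(C)C)[C@@H]12)(C(C)C)C(C)C | intermediate
18 | oxepane methyl ester: C3 quaternary (methyl, CO2Me), C2 OTIPS, trans-fused to ring A, C11 alkenyl triflate | CC(C)[Si](O[C@@H]1[C@](C)(C(=O)OC)OC[C@H](C)[C@@H]2CC=C(OS(=O)(=O)C(F)(F)F)[C@@H](CO[Si](C)(C)C(C)(C)C)[C@@H]12)(C(C)C)C(C)C | intermediate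
19 | C11-methyl cyclohexene (C11=C12) oxepane ester | CC(C)[Si](O[C@@H]1[C@](C)(C(=O)OC)OC[C@H](C)[C@@H]2CC=C(C)[C@@H](CO[Si](C)(C)C(C)(C)C)[C@@H]12)(C(C)C)C(C)C | intermediate
20 | C11 tertiary hydroperoxide, not isolated | CC(C)[Si](O[C@@H]1[C@](C)(C(=O)OC)OC[C@H](C)[C@@H]2CC[C@](C)(OO)[C@@H](CO[Si](C)(C)C(C)(C)C)[C@@H]12)(C(C)C)C(C)C | intermediate
21 | C11 tertiary alcohol (hydroxyl axial, trans to C9) | CC(C)[Si](O[C@@H]1[C@](C)(C(=O)OC)OC[C@H](C)[C@@H]2CC[C@](C)(O)[C@@H](CO[Si](C)(C)C(C)(C)C)[C@@H]12)(C(C)C)C(C)C | intermediate
22 | C4 aldehyde | CC(C)[Si](O[C@@H]1[C@](C)(C=O)OC[C@H](C)[C@@H]2CC[C@](C)(O)[C@@H](CO[Si](C)(C)C(C)(C)C)[C@@H]12)(C(C)C)C(C)C | intermediate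
23 | C4 homoallylic alcohol | CC(C)[Si](O[C@@H]1[C@](C)([C@H](O)CC=C)OC[C@H](C)[C@@H]2CC[C@](C)(O)[C@@H](CO[Si](C)(C)C(C)(C)C)[C@@H]12)(C(C)C)C(C)C | intermediate
24 | C4 octanoate | CC(C)[Si](O[C@@H]1[C@](C)([C@H](OC(=O)CCCCCCC)CC=C)OC[C@H](C)[C@@H]2CC[C@](C)(O)[C@@H](CO[Si](C)(C)C(C)(C)C)[C@@H]12)(C(C)C)C(C)C | intermediate
25 | triol (free C2, C9 and C11 hydroxyls; C4 octanoate) | O[C@@H]1[C@](C)([C@H](OC(=O)CCCCCCC)CC=C)OC[C@H](C)[C@@H]2CC[C@](C)(O)[C@@H](CO)[C@@H]12 | intermediate
26 | C9 hydroxy aldehyde (open form), not isolated | O[C@@H]1[C@](C)([C@H](OC(=O)CCCCCCC)CC=C)OC[C@H](C)[C@@H]2CC[C@](C)(O)[C@@H](C=O)[C@@H]12 | intermediate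
27 | C9 lactol, tetrahydrofuran ring closed (C9 anomers) | OC1O[C@@H]2[C@](C)([C@H](OC(=O)CCCCCCC)CC=C)OC[C@H](C)[C@@H]3CC[C@](C)(O)[C@@H]1[C@@H]23 | intermediate
28 | C9 propargyl compound | C#CC[C@@H]1O[C@@H]2[C@](C)([C@H](OC(=O)CCCCCCC)CC=C)OC[C@H](C)[C@@H]3CC[C@](C)(O)[C@@H]1[C@@H]23 | intermediate
29 | (Z)-2-iodoalkenyl-9-BBN with the C11 oxygen as 9-BBN borinate, not isolated | I/C(C[C@@H]1O[C@@H]2[C@](C)([C@H](OC(=O)CCCCCCC)CC=C)OC[C@H](C)[C@@H]3CC[C@](C)(OB4C5CCCC4CCC5)[C@@H]1[C@@H]23)=C\B6C7CCCC6CCC7 | intermediate
30 | 2-iodoalkene (C7 iodide) | C=C(I)C[C@@H]1O[C@@H]2[C@](C)([C@H](OC(=O)CCCCCCC)CC=C)OC[C@H](C)[C@@H]3CC[C@](C)(O)[C@@H]1[C@@H]23 | intermediate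
31 | vicinal diol from the terminal alkene (C6 epimers), not isolated | C=C(I)C[C@@H]1O[C@@H]2[C@](C)([C@H](OC(=O)CCCCCCC)CC(O)CO)OC[C@H](C)[C@@H]3CC[C@](C)(O)[C@@H]1[C@@H]23 | intermediate
32 | C6 aldehyde with C7 alkenyl iodide | C=C(I)C[C@@H]1O[C@@H]2[C@](C)([C@H](OC(=O)CCCCCCC)CC=O)OC[C@H](C)[C@@H]3CC[C@](C)(O)[C@@H]1[C@@H]23 | intermediate
33 | target CNP0398453.2 | C=C1C[C@@H]2O[C@H]3[C@H]4[C@@H](CC[C@](C)(O)[C@H]42)[C@@H](C)CO[C@@]3(C)[C@H](OC(=O)CCCCCCC)C[C@H]1O | target

**Step count and risks**

Total step count: 24. Longest linear sequence: 21 steps (1 → 4 → 8 → 14 → 18 → 33, that is steps 1–3, 6–11 and 13–24; the branch from furfuryl alcohol is 20 steps).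

Steps most likely to fail:

1. Step 13 (labelled step). The carbenoid may be lost by 1,2-hydride migration, the ylide may collapse by proton transfer before the 1,2-shift, or the ring-closing C2–C3 bond formation may show low facial selectivity at C3. The fallback sets out from 14 and uses methyl diazoacetate with Rh2(OAc)4 in CH2Cl2, a carbenoid without β-hydrogen and the diazo partner for which ring expansion of cyclic acetals through oxonium ylides is established. This should give the C3-unsubstituted oxepane ester F1 (C3 epimers, both usable). Deprotonation with LiN(iPr)2 at −78 °C and methylation with MeI, which exocyclic ester enolates take from the equatorial side, should then give 18, where the route is rejoined.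

2. Step 10. The risk is poor facial selectivity in the delivery of hydrogen to the exocyclic alkene. The fallback sets out from 11 and replaces catalytic hydrogenation by hydroboration with the bulkier 9-BBN (equatorial approach) and oxidation with NaBO3, which should give the axial C15 hydroxymethyl compound F2. Tosylation (TsCl, pyridine) gives the tosylate F3, and reduction with LiBHEt3 returns to 12.

3. Step 24. The risks are slow ring closure with protonation of the alkenylchromium species, oligomerisation, or poor facial selectivity at the aldehyde. The fallback sets out from alkyne 28 and replaces steps 22 to 24. Lemieux–Johnson cleavage of the terminal alkene (OsO4, NaIO4, 2,6-lutidine) gives the ynal F4. Reductive alkyne–aldehyde macrocyclisation with Ni(cod)2, a bulky N-heterocyclic carbene ligand (1,3-bis(2,6-diisopropylphenyl)imidazol-2-ylidene) and Et3SiH forms the carbon–carbon bond at the internal alkyne carbon and should give the C6 triethylsilyl ether with the exocyclic methylene, F5. HF·pyridine then gives 33.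

Further compounds
F1 | step 13 | C3-unsubstituted oxepane methyl ester (C3 epimers) | CC(C)[Si](O[C@@H]1C(C(=O)OC)OC[C@H](C)[C@@H]2CC=C(OS(=O)(=O)C(F)(F)F)[C@@H](CO[Si](C)(C)C(C)(C)C)[C@@H]12)(C(C)C)C(C)C
F2 | step 10 | C15 hydroxymethyl compound (CH2OH axial) | CC(C)[Si](O[C@@H]1OC[C@H](CO)[C@@H]2CC=C(O[Si](C)(C)C(C)(C)C)[C@@H](CO[Si](C)(C)C(C)(C)C)[C@@H]12)(C(C)C)C(C)C
F3 | step 10 | C15 tosyloxymethyl compound | CC(C)[Si](O[C@@H]1OC[C@H](COS(=O)(=O)c3ccc(C)cc3)[C@@H]2CC=C(O[Si](C)(C)C(C)(C)C)[C@@H](CO[Si](C)(C)C(C)(C)C)[C@@H]12)(C(C)C)C(C)C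
F4 | step 24 | ynal (C6 aldehyde, C9 propargyl) | C#CC[C@@H]1O[C@@H]2[C@](C)([C@H](OC(=O)CCCCCCC)CC=O)OC[C@H](C)[C@@H]3CC[C@](C)(O)[C@@H]1[C@@H]23
F5 | step 24 | C6 triethylsilyl ether of the target | C=C1C[C@@H]2O[C@H]3[C@H]4[C@@H](CC[C@](C)(O)[C@H]42)[C@@H](C)CO[C@@]3(C)[C@H](OC(=O)CCCCCCC)C[C@H]1O[Si](CC)(CC)CC
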